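Assumption: the target has no stereocentre and no stereogenic double bond, so it is achiral; the "single enantiomer" is the compound itself and no stereocontrol is needed.

**Retrosynthetic overview**
1. The target is a tridepside of three orsellinate units (rings A, B, C); the two aryl ester C–O bonds are disconnected to give methyl orsellinate (ring A), a 4-O-benzyl-2-O-methyl acid (ring B) and a 2-O-benzyl-4-O-methyl acid (ring C).
2. All three rings come from one intermediate, methyl orsellinate 6, by regioselective O-alkylation (the non-chelated 4-OH reacts first) and saponification.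
3. The orsellinate ring is built de novo: intermolecular Michael addition of methyl acetoacetate to methyl crotonate (key C–C bond), Dieckmann ring closure, then aromatisation by bromination/dehydrobromination and hydrogenolysis.
4. Order: the carbocycle is formed once (steps 1–3), then A + B gives A–B, then C is attached, and a final debenzylation gives the target.

**Route**

Step 1
Reactants: 1 methyl acetoacetate; 2 methyl (E)-but-2-enoate (methyl crotonate)
Product: 4 methyl 6-methyl-2,4-dioxocyclohexane-1-carboxylate (methyl dihydroorsellinate; racemic), via dimethyl 2-acetyl-3-methylpentanedioate 3 (not isolated)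
Conditions: NaOMe (1.1 equiv), MeOH, reflux, 16 h; then aq. HCl, 0 °C
Reagents that add atoms: none
Why: The acetoacetate enolate adds to the crotonate in an intermolecular Michael reaction (key C–C bond) and adduct 3 closes by an intramolecular Claisen (Dieckmann) condensation driven by formation of the 1,3-dione enolate; the two stereocentres formed are racemic and are erased on aromatisation.

Step 2
Reactants: 4 methyl 6-methyl-2,4-dioxocyclohexane-1-carboxylate
Product: 5 methyl 3,5-dibromo-2,4-dihydroxy-6-methylbenzoate
Conditions: Br2 (3.1 equiv), AcOH, rt, 16 h; pour into water, filter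
Reagents that add atoms: bromine, BrBr
Why: α-Bromination of the enolised 1,3-dione and loss of HBr aromatise the ring (bromination–dehydrobromination), and the electron-rich resorcinol then takes up bromine at both free ring positions by electrophilic aromatic substitution, giving one crystalline product.

Step 3
Reactants: 5 methyl 3,5-dibromo-2,4-dihydroxy-6-methylbenzoate
Product: 6 methyl 2,4-dihydroxy-6-methylbenzoate (methyl orsellinate)
Conditions: H2 (1 atm), 10% Pd/C, NaOAc (2.5 equiv), MeOH, rt
Reagents that add atoms: none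
Why: Catalytic hydrogenolysis cleaves both aryl C–Br bonds while NaOAc buffers the HBr, and the ester, phenols and arene are untouched.

Step 4
Reactants: 6 methyl 2,4-dihydroxy-6-methylbenzoate
Product: 7 methyl 4-(benzyloxy)-2-hydroxy-6-methylbenzoate
Conditions: BnBr (1.05 equiv), K2CO3 (1.2 equiv), acetone, reflux
Reagents that add atoms: benzyl bromide, BrCc1ccccc1
Why: Williamson etherification is selective for the 4-OH, which is more acidic and unhindered, whereas the 2-OH is hydrogen-bonded to the ester carbonyl.

Step 5
Reactants: 7 methyl 4-(benzyloxy)-2-hydroxy-6-methylbenzoate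
Product: 8 methyl 4-(benzyloxy)-2-methoxy-6-methylbenzoate
Conditions: MeI (3 equiv), K2CO3 (2 equiv), DMF, 50 °C
Reagents that add atoms: iodomethane, CI
Why: Williamson etherification with excess MeI in a dipolar aprotic solvent overcomes the hydrogen bond of the remaining chelated phenol.

Step 6
Reactants: 8 methyl 4-(benzyloxy)-2-methoxy-6-methylbenzoate
Product: 9 4-(benzyloxy)-2-methoxy-6-methylbenzoic acid
Conditions: KOH (5 equiv), DMSO/H2O (4:1), 90 °C; then cold 2 M HCl
Reagents that add atoms: potassium hydroxide, [K+].[OH-]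
Why: Saponification of the di-ortho-substituted ester needs poorly solvated hydroxide in hot DMSO; both ethers are inert to base and the fully O-alkylated acid does not decarboxylate on cold acidification.

Step 7
Reactants: 9 4-(benzyloxy)-2-methoxy-6-methylbenzoic acid
Product: 10 4-(benzyloxy)-2-methoxy-6-methylbenzoyl chloride
Conditions: (COCl)2 (1.5 equiv), DMF (cat.), CH2Cl2, 0 °C to rt; evaporate, use crude
Reagents that add atoms: oxalyl chloride, ClC(=O)C(=O)Cl
Why: Acid chloride formation through the Vilsmeier-type chloroiminium species is mild and neutral enough to spare the benzyl ether and the electron-rich ring.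

Step 8
Reactants: 10 4-(benzyloxy)-2-methoxy-6-methylbenzoyl chloride; 6 methyl 2,4-dihydroxy-6-methylbenzoate
Product: 11 methyl 4-{[4-(benzyloxy)-2-methoxy-6-methylbenzoyl]oxy}-2-hydroxy-6-methylbenzoate
Conditions: Et3N (1.5 equiv), DMAP (0.1 equiv), CH2Cl2, 0 °C to rt
Reagents that add atoms: none
Why: DMAP-catalysed nucleophilic acyl substitution acylates only the free 4-OH of 6, because the 2-OH is hydrogen-bonded to and flanked by the ester.

Step 9
Reactants: 11 methyl 4-{[4-(benzyloxy)-2-methoxy-6-methylbenzoyl]oxy}-2-hydroxy-6-methylbenzoate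
Product: 12 methyl 2-hydroxy-4-[(4-hydroxy-2-methoxy-6-methylbenzoyl)oxy]-6-methylbenzoate
Conditions: H2 (1 atm), 10% Pd/C, EtOAc, rt
Reagents that add atoms: none
Why: Hydrogenolysis removes the benzyl ether, and the aryl ester (depside) link and the methyl ester are stable to H2 over Pd/C.

Step 10
Reactants: 6 methyl 2,4-dihydroxy-6-methylbenzoate
Product: 13 methyl 2-hydroxy-4-methoxy-6-methylbenzoate (methyl everninate)
Conditions: MeI (1.1 equiv), K2CO3 (1.2 equiv), acetone, reflux
Reagents that add atoms: iodomethane, CI
Why: Regioselective Williamson methylation of the non-chelated 4-OH, by the same selectivity as in step 4.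

Step 11
Reactants: 13 methyl 2-hydroxy-4-methoxy-6-methylbenzoate
Product: 14 methyl 2-(benzyloxy)-4-methoxy-6-methylbenzoate
Conditions: BnBr (1.5 equiv), K2CO3 (2 equiv), DMF, 70 °C
Reagents that add atoms: benzyl bromide, BrCc1ccccc1
Why: Williamson benzylation under more forcing conditions caps the chelated 2-OH so that it cannot interfere with carboxyl activation later.

Step 12
Reactants: 14 methyl 2-(benzyloxy)-4-methoxy-6-methylbenzoate
Product: 15 2-(benzyloxy)-4-methoxy-6-methylbenzoic acid
Conditions: KOH (5 equiv), DMSO/H2O (4:1), 90 °C; then cold 2 M HCl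
Reagents that add atoms: potassium hydroxide, [K+].[OH-]
Why: Saponification of the hindered ester with hydroxide in hot DMSO, as in step 6, with base-stable ethers.

Step 13
Reactants: 15 2-(benzyloxy)-4-methoxy-6-methylbenzoic acid
Product: 16 2-(benzyloxy)-4-methoxy-6-methylbenzoyl chloride
Conditions: (COCl)2 (1.5 equiv), DMF (cat.), CH2Cl2, 0 °C to rt; evaporate, use crude
Reagents that add atoms: oxalyl chloride, ClC(=O)C(=O)Cl
Why: Mild acid chloride formation through the Vilsmeier-type intermediate, as in step 7.

Step 14
Reactants: 16 2-(benzyloxy)-4-methoxy-6-methylbenzoyl chloride; 12 methyl 2-hydroxy-4-[(4-hydroxy-2-methoxy-6-methylbenzoyl)oxy]-6-methylbenzoate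
Product: 17 methyl 4-[(4-{[2-(benzyloxy)-4-methoxy-6-methylbenzoyl]oxy}-2-methoxy-6-methylbenzoyl)oxy]-2-hydroxy-6-methylbenzoate
Conditions: Et3N (1.5 equiv), DMAP (0.1 equiv), CH2Cl2, 0 °C to rt
Reagents that add atoms: none
Why: Nucleophilic acyl substitution occurs at the only non-chelated phenol of 12 (the ring B 4-OH), while the ring A 2-OH stays hydrogen-bonded to its ester and unreactive.

Step 15
Reactants: 17 methyl 4-[(4-{[2-(benzyloxy)-4-methoxy-6-methylbenzoyl]oxy}-2-methoxy-6-methylbenzoyl)oxy]-2-hydroxy-6-methylbenzoate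
Product: 18 methyl 2-hydroxy-4-({4-[(2-hydroxy-4-methoxy-6-methylbenzoyl)oxy]-2-methoxy-6-methylbenzoyl}oxy)-6-methylbenzoate (target)
Conditions: H2 (1 atm), 10% Pd/C, EtOAc, rt
Reagents that add atoms: none
Why: Hydrogenolysis of the last benzyl ether frees the ring C 2-OH; both depside esters and the methyl ester survive, and there is no stereocentre to set.

**Compound list**
1 | methyl acetoacetate | CC(=O)CC(=O)OC | starting material
2 | methyl (E)-but-2-enoate (methyl crotonate) | C/C=C/C(=O)OC | starting material
3 | dimethyl 2-acetyl-3-methylpentanedioate (racemic diastereomer mixture) | COC(=O)CC(C)C(C(C)=O)C(=O)OC | intermediate (not isolated)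
4 | methyl 6-methyl-2,4-dioxocyclohexane-1-carboxylate (racemic, largely enolised) | COC(=O)C1C(C)CC(=O)CC1=O | intermediate
5 | methyl 3,5-dibromo-2,4-dihydroxy-6-methylbenzoate | COC(=O)c1c(C)c(Br)c(O)c(Br)c1O | intermediate
6 | methyl 2,4-dihydroxy-6-methylbenzoate (methyl orsellinate) | COC(=O)c1c(C)cc(O)cc1O | intermediate
7 | methyl 4-(benzyloxy)-2-hydroxy-6-methylbenzoate | COC(=O)c1c(C)cc(OCc2ccccc2)cc1O | intermediate
8 | methyl 4-(benzyloxy)-2-methoxy-6-methylbenzoate | COC(=O)c1c(C)cc(OCc2ccccc2)cc1OC | intermediate
9 | 4-(benzyloxy)-2-methoxy-6-methylbenzoic acid | OC(=O)c1c(C)cc(OCc2ccccc2)cc1OC | intermediate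
10 | 4-(benzyloxy)-2-methoxy-6-methylbenzoyl chloride | ClC(=O)c1c(C)cc(OCc2ccccc2)cc1OC | intermediate
11 | methyl 4-{[4-(benzyloxy)-2-methoxy-6-methylbenzoyl]oxy}-2-hydroxy-6-methylbenzoate | COC(=O)c1c(C)cc(OC(=O)c2c(C)cc(OCc3ccccc3)cc2OC)cc1O | intermediate
12 | methyl 2-hydroxy-4-[(4-hydroxy-2-methoxy-6-methylbenzoyl)oxy]-6-methylbenzoate | COC(=O)c1c(C)cc(OC(=O)c2c(C)cc(O)cc2OC)cc1O | intermediate
13 | methyl 2-hydroxy-4-methoxy-6-methylbenzoate (methyl everninate) | COC(=O)c1c(C)cc(OC)cc1O | intermediate
14 | methyl 2-(benzyloxy)-4-methoxy-6-methylbenzoate | COC(=O)c1c(C)cc(OC)cc1OCc1ccccc1 | intermediate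
15 | 2-(benzyloxy)-4-methoxy-6-methylbenzoic acid | OC(=O)c1c(C)cc(OC)cc1OCc1ccccc1 | intermediate
16 | 2-(benzyloxy)-4-methoxy-6-methylbenzoyl chloride | ClC(=O)c1c(C)cc(OC)cc1OCc1ccccc1 | intermediate
17 | methyl 4-[(4-{[2-(benzyloxy)-4-methoxy-6-methylbenzoyl]oxy}-2-methoxy-6-methylbenzoyl)oxy]-2-hydroxy-6-methylbenzoate | COC(=O)c1c(C)cc(OC(=O)c2c(C)cc(OC(=O)c3c(C)cc(OC)cc3OCc3ccccc3)cc2OC)cc1O | intermediate
18 | methyl 2-hydroxy-4-({4-[(2-hydroxy-4-methoxy-6-methylbenzoyl)oxy]-2-methoxy-6-methylbenzoyl}oxy)-6-methylbenzoate | COC(=O)c1c(C)cc(OC(=O)c2c(C)cc(OC(=O)c3c(C)cc(OC)cc3O)cc2OC)cc1O | target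

**Totals**
Total step count: 15.
Longest linear sequence: 11 steps (steps 1–9, 14, 15).

**Three steps most likely to fail, with fallbacks**

Step 2 (aromatising bromination; risk of under- or over-brominated mixtures). The fallback sets out from compound 1 and comes back at compound 6, bypassing 4 and 5. Methyl acetoacetate 1 is converted into its dianion with NaH and then n-BuLi in THF at 0 °C, and the mixture is warmed and refluxed. The terminal carbanion of one molecule attacks the ester of a second in an intermolecular Claisen condensation to give methyl 3,5,7-trioxooctanoate F1. F1 is not isolated; it cyclises by intramolecular aldol condensation between C-2 and the C-7 ketone and aromatises by loss of water, giving methyl orsellinate 6 after acidic work-up.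

Step 8 (first depside coupling; risk of sluggish reaction of the hindered acid chloride or loss of 4-OH over 2-OH selectivity under basic conditions). The fallback sets out from compound 9 and comes back at compound 11. Acid 9 and phenol 6 are stirred with trifluoroacetic anhydride in dry toluene at rt, with no base. The acid forms 4-(benzyloxy)-2-methoxy-6-methylbenzoic trifluoroacetic anhydride F2 in the flask. This acylium-type donor acylates only the non-chelated 4-OH of 6 under acidic conditions, and any phenol trifluoroacetate is removed by the NaHCO3 wash, giving 11.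

Step 14 (second depside coupling; risk of competing acylation of the ring A phenol or acyl scrambling of the existing depside link in 12). The fallback reverses the order of assembly: it sets out from compound 9 and comes back at compound 17.
- Acid 9 is esterified with N,N-dimethylformamide di-tert-butyl acetal in toluene at 80 °C to give tert-butyl 4-(benzyloxy)-2-methoxy-6-methylbenzoate F3.
- Hydrogenolysis (H2, 10% Pd/C, EtOAc) gives tert-butyl 4-hydroxy-2-methoxy-6-methylbenzoate F4, which has a single phenol.
- Acylation of F4 with acid chloride 16 (Et3N, cat. DMAP, CH2Cl2) gives tert-butyl 4-{[2-(benzyloxy)-4-methoxy-6-methylbenzoyl]oxy}-2-methoxy-6-methylbenzoate F5.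
- Brief treatment with CF3CO2H in CH2Cl2 at 0 °C to rt cleaves the tert-butyl ester to 4-{[2-(benzyloxy)-4-methoxy-6-methylbenzoyl]oxy}-2-methoxy-6-methylbenzoic acid F6.
- F6 is condensed with methyl orsellinate 6 using trifluoroacetic anhydride in toluene at rt, through 4-{[2-(benzyloxy)-4-methoxy-6-methylbenzoyl]oxy}-2-methoxy-6-methylbenzoic trifluoroacetic anhydride F7 (not isolated), to give 17, which goes on to step 15 unchanged.

**Further compounds**
F1 | step 2 | methyl 3,5,7-trioxooctanoate | COC(=O)CC(=O)CC(=O)CC(C)=O
F2 | step 8 | 4-(benzyloxy)-2-methoxy-6-methylbenzoic trifluoroacetic anhydride | O=C(OC(=O)C(F)(F)F)c1c(C)cc(OCc2ccccc2)cc1OC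
F3 | step 14 | tert-butyl 4-(benzyloxy)-2-methoxy-6-methylbenzoate | CC(C)(C)OC(=O)c1c(C)cc(OCc2ccccc2)cc1OC
F4 | step 14 | tert-butyl 4-hydroxy-2-methoxy-6-methylbenzoate | CC(C)(C)OC(=O)c1c(C)cc(O)cc1OC
F5 | step 14 | tert-butyl 4-{[2-(benzyloxy)-4-methoxy-6-methylbenzoyl]oxy}-2-methoxy-6-methylbenzoate | CC(C)(C)OC(=O)c1c(C)cc(OC(=O)c2c(C)cc(OC)cc2OCc2ccccc2)cc1OC
F6 | step 14 | 4-{[2-(benzyloxy)-4-methoxy-6-methylbenzoyl]oxy}-2-methoxy-6-methylbenzoic acid | OC(=O)c1c(C)cc(OC(=O)c2c(C)cc(OC)cc2OCc2ccccc2)cc1OC
F7 | step 14 | 4-{[2-(benzyloxy)-4-methoxy-6-methylbenzoyl]oxy}-2-methoxy-6-methylbenzoic trifluoroacetic anhydride | O=C(OC(=O)C(F)(F)F)c1c(C)cc(OC(=O)c2c(C)cc(OC)cc2OCc2ccccc2)cc1OC
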